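**Retrosynthetic overview**
- The plan rests on one feature of ring C. C4 is an unsubstituted CH2 held between C4a of the phloroglucinol-type ring A and the C3 carbinol. This is the pattern an arene leaves when it opens a C3–C4 terminal epoxide at the CH2 end.
- Disconnections: the C3–O acyl bond (vanillate ester, followed only by global debenzylation); C4–C4a by intramolecular Friedel–Crafts epoxide opening; C2–O1 by Mitsunobu inversion of an erythro epoxy alcohol; the oxirane and the C2 carbinol by Sharpless kinetic resolution of an aryl vinyl carbinol.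
- Ring order: ring A, ring B and the vanillate ring are bought. The oxirane is made first and is then consumed to close ring C, the only skeletal ring built.
- C2 and C3 are both fixed before ring C closes, so the threo epoxy ether maps directly onto the 2,3-cis (2R,3R) chroman.

Key step: step 4

Assumption: open-chain intermediates carry the flavan atom labels they will end up with (O1, C2, C3, C4, C4a, C8a); erythro and threo refer to the C2–O and C3–O bonds in a Fischer projection of the C2–C3–C4 chain; 3,5-bis(benzyloxy)phenol is taken as purchasable.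

**Step 1**
Reactants: 1 3,4-bis(benzyloxy)benzaldehyde; 2 vinylmagnesium bromide
Product: 4 (±)-1-[3,4-bis(benzyloxy)phenyl]prop-2-en-1-ol, via bromomagnesium alkoxide 3 (not isolated)
Conditions: THF, 0 °C; then sat. aq NH4Cl
Reagents that add atoms: none
Why: Grignard 1,2-addition to a non-enolisable aromatic aldehyde is fast, benzyl ethers are inert to it, and the carbinol (future C2) is made racemic on purpose because the next step resolves it.

**Step 2**
Reactants: 4 (±)-1-[3,4-bis(benzyloxy)phenyl]prop-2-en-1-ol
Product: 5 (S)-[3,4-bis(benzyloxy)phenyl][(2R)-oxiran-2-yl]methanol (erythro epoxy alcohol)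
Conditions: Ti(OiPr)4 (0.15 equiv), L-(+)-DIPT (0.2 equiv), t-BuOOH (0.45 equiv, decane), 4 Å MS, CH2Cl2, −20 °C
Reagents that add atoms: tert-butyl hydroperoxide, CC(C)(C)OO
Why: Sharpless kinetic resolution (titanium tartrate catalysed epoxidation of a secondary allylic alcohol): with L-(+)-diisopropyl tartrate the (R)-carbinol is the fast-reacting enantiomer and takes up oxygen on the alkene face that leads to the erythro epoxy alcohol, so that stopping short of half conversion sets C3 as the (R)-oxirane carbon and selects one C2 configuration (its descriptor changes from R to S only because oxiranyl outranks aryl whereas aryl outranks vinyl), while the (S)-carbinol stays unreacted and is removed by chromatography.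

**Step 3**
Reactants: 5 (S)-[3,4-bis(benzyloxy)phenyl][(2R)-oxiran-2-yl]methanol; 6 3,5-bis(benzyloxy)phenol
Product: 8 (2R)-2-{(R)-[3,5-bis(benzyloxy)phenoxy][3,4-bis(benzyloxy)phenyl]methyl}oxirane (threo epoxy ether), via alkoxyphosphonium aryloxide 7 (not isolated)
Conditions: PPh3, DIAD, toluene, 0 °C → rt
Reagents that add atoms: none
Why: Mitsunobu etherification: the phenol protonates the PPh3–DIAD betaine, the carbinol is activated as alkoxyphosphonium ion 7 and the aryloxide displaces Ph3P=O in an SN2 step with inversion at C2, which converts the erythro alcohol into the threo (R,R) ether, the essentially neutral medium leaving the oxirane intact and the inductively withdrawing oxirane, the apolar solvent and the low temperature holding back ionisation at the electron-rich benzylic carbon.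

**Step 4**
Reactants: 8 (2R)-2-{(R)-[3,5-bis(benzyloxy)phenoxy][3,4-bis(benzyloxy)phenyl]methyl}oxirane
Product: 10 (2R,3R)-5,7-bis(benzyloxy)-2-[3,4-bis(benzyloxy)phenyl]chroman-3-ol (5,7,3',4'-tetra-O-benzyl-(−)-epicatechin), via arenium zwitterion 9 (not isolated)
Conditions: BF3·OEt2 (0.3 equiv), CH2Cl2 (high dilution), −78 → −40 °C; then Et3N, aq NaHCO3
Reagents that add atoms: none
Why: BF3 coordinates the oxirane oxygen and the ring A carbon ortho to O1, which sits ortho or para to all three oxygen donors, attacks the unsubstituted epoxide carbon C4 at the rear of its C–O bond to give arenium zwitterion 9, whose C4a proton then moves to the boron alkoxide, so that ring A rearomatises, the C3 hydroxyl is released and BF3 is returned for turnover. The closest known reaction type is the Lewis-acid- or fluoroalcohol-promoted intramolecular Friedel–Crafts alkylation of aryl glycidyl ethers, which delivers chroman-3-ols. Ring C closes in the 6-endo-tet mode, both epoxide carbons ending up inside the new six-membered ring (O1, C2, C3, C4, C4a, C8a). No stereocentre is created, since C4 stays CH2 and C4a returns to sp2, and none of the bonds at C2 or C3 is broken, so the (R,R)-threo ether is transcribed into the 2,3-cis (2R,3R) chroman. The step needs 6-endo attack at C4 instead of 5-exo attack at C3, and this is secured by the open primary terminus, by the neighbouring C2–O1 dipole that disfavours positive charge at C3 and by the inherent preference of Friedel–Crafts cyclialkylation for six- over five-membered rings. It also needs ring closure to outpace heterolysis of the doubly activated C2–O1 bond and 1,2-shifts at the activated epoxide, which the phloroglucinol-level nucleophilicity of ring A, a substoichiometric charge of BF3, high dilution and low temperature should ensure; positional selectivity on ring A needs no control, because the two carbons ortho to O1 are interchanged by rotation about the aryl–O1 bond and the carbon para to O1 is out of reach.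

**Step 5**
Reactants: 10 5,7,3',4'-tetra-O-benzyl-(−)-epicatechin; 11 4-(benzyloxy)-3-methoxybenzoic acid
Product: 13 (2R,3R)-5,7-bis(benzyloxy)-2-[3,4-bis(benzyloxy)phenyl]chroman-3-yl 4-(benzyloxy)-3-methoxybenzoate, via O-acylisourea 12 (not isolated)
Conditions: DCC, DMAP (cat.), CH2Cl2, 0 °C → rt
Reagents that add atoms: none
Why: Steglich esterification: DCC converts acid 11 into O-acylisourea 12 and 4-(dimethylamino)pyridine relays the acyl group to the hindered axial 3-hydroxyl under neutral conditions in which no bond at C2 or C3 is broken, so both configurations are retained.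

**Step 6**
Reactants: 13 (2R,3R)-5,7-bis(benzyloxy)-2-[3,4-bis(benzyloxy)phenyl]chroman-3-yl 4-(benzyloxy)-3-methoxybenzoate
Product: 14 (2R,3R)-2-(3,4-dihydroxyphenyl)-5,7-dihydroxychroman-3-yl 4-hydroxy-3-methoxybenzoate ((−)-epicatechin 3-O-vanillate, CNP0302437.1)
Conditions: H2 (1 atm), Pd(OH)2/C, THF–MeOH, rt
Reagents that add atoms: none
Why: Catalytic hydrogenolysis removes all five O-benzyl groups in one neutral operation that spares the C3 ester and offers no basic medium for C2 epimerisation or acyl migration, and at atmospheric pressure and room temperature the cyclic C2–O1 ether of a flavan-3-ol should remain intact.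

**Compound list**
1 | 3,4-bis(benzyloxy)benzaldehyde | O=Cc1ccc(OCc2ccccc2)c(OCc2ccccc2)c1 | starting material
2 | vinylmagnesium bromide | C=C[Mg]Br | starting material
3 | bromomagnesium 1-[3,4-bis(benzyloxy)phenyl]prop-2-en-1-olate (racemic) | C=CC(O[Mg]Br)c1ccc(OCc2ccccc2)c(OCc2ccccc2)c1 | intermediate
4 | (±)-1-[3,4-bis(benzyloxy)phenyl]prop-2-en-1-ol | C=CC(O)c1ccc(OCc2ccccc2)c(OCc2ccccc2)c1 | intermediate
5 | (S)-[3,4-bis(benzyloxy)phenyl][(2R)-oxiran-2-yl]methanol | O[C@H]([C@H]1CO1)c1ccc(OCc2ccccc2)c(OCc2ccccc2)c1 | intermediate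
6 | 3,5-bis(benzyloxy)phenol | Oc1cc(OCc2ccccc2)cc(OCc2ccccc2)c1 | starting material
7 | alkoxy(triphenyl)phosphonium ion of 5 paired with the aryloxide of 6 | c1ccccc1[P+](c1ccccc1)(c1ccccc1)O[C@H]([C@H]1CO1)c1ccc(OCc2ccccc2)c(OCc2ccccc2)c1.[O-]c1cc(OCc2ccccc2)cc(OCc2ccccc2)c1 | intermediate
8 | (2R)-2-{(R)-[3,5-bis(benzyloxy)phenoxy][3,4-bis(benzyloxy)phenyl]methyl}oxirane | c1c(OCc2ccccc2)cc(OCc2ccccc2)cc1O[C@@H]([C@H]1CO1)c1ccc(OCc2ccccc2)c(OCc2ccccc2)c1 | intermediate
9 | arenium trifluoroborate zwitterion (C4a sp3, transient and not specified) | F[B-](F)(F)O[C@@H]1CC2C(OCc3ccccc3)=CC(=[O+]Cc3ccccc3)C=C2O[C@@H]1c1ccc(OCc2ccccc2)c(OCc2ccccc2)c1 | intermediate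
10 | (2R,3R)-5,7-bis(benzyloxy)-2-[3,4-bis(benzyloxy)phenyl]chroman-3-ol | O[C@@H]1Cc2c(OCc3ccccc3)cc(OCc3ccccc3)cc2O[C@@H]1c1ccc(OCc2ccccc2)c(OCc2ccccc2)c1 | intermediate
11 | 4-(benzyloxy)-3-methoxybenzoic acid | COc1cc(C(=O)O)ccc1OCc1ccccc1 | starting material
12 | O-acylisourea from 11 and DCC | COc1cc(C(=O)OC(=NC2CCCCC2)NC2CCCCC2)ccc1OCc1ccccc1 | intermediate
13 | (2R,3R)-5,7-bis(benzyloxy)-2-[3,4-bis(benzyloxy)phenyl]chroman-3-yl 4-(benzyloxy)-3-methoxybenzoate | COc1cc(C(=O)O[C@@H]2Cc3c(OCc4ccccc4)cc(OCc4ccccc4)cc3O[C@@H]2c2ccc(OCc3ccccc3)c(OCc3ccccc3)c2)ccc1OCc1ccccc1 | intermediate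
14 | (2R,3R)-2-(3,4-dihydroxyphenyl)-5,7-dihydroxychroman-3-yl 4-hydroxy-3-methoxybenzoate | COc1cc(C(=O)O[C@@H]2Cc3c(O)cc(O)cc3O[C@@H]2c2ccc(O)c(O)c2)ccc1O | target

Total step count: 6
Longest linear sequence: 6 steps (1 → 14)

**Steps most likely to fail**

First, step 4.
- **Risk:** Lewis-acid-induced heterolysis of the C2–O1 bond, an aryl or hydride 1,2-shift at the activated epoxide, or 5-exo closure may overtake the 6-endo alkylation.
- **Fallback:** it reverses the polarity of the C4–C4a bond formation (Parham cyclialkylation), sets out from 5 and 6, and comes back at 10.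
- Phenol 6 is iodinated ortho to its hydroxyl with N-iodosuccinimide to 3,5-bis(benzyloxy)-2-iodophenol F1.
- Mitsunobu coupling of F1 with 5 under the conditions of step 3 should give (2R)-2-{(R)-[3,5-bis(benzyloxy)-2-iodophenoxy][3,4-bis(benzyloxy)phenyl]methyl}oxirane F2.
- LiBr–AcOH in THF opens the oxirane at its CH2 end to (1R,2S)-1-[3,5-bis(benzyloxy)-2-iodophenoxy]-1-[3,4-bis(benzyloxy)phenyl]-3-bromopropan-2-ol F3.
- TESCl–imidazole converts F3 into its triethylsilyl ether F4.
- Iodine–lithium exchange with n-BuLi in THF at −78 °C places the carbanion on the future C4a. It displaces the primary bromide in a 6-exo-tet closure to 5,7,3',4'-tetra-O-benzyl-3-O-triethylsilyl-(−)-epicatechin F5.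
- Bu4NF then frees the 3-hydroxyl to give 10.
- No acid meets the benzylic ether, and the ring size is fixed by the position of the bromide.

Second, step 3.
- **Risk:** the alkoxyphosphonium ion may ionise at the electron-rich benzylic carbon, which would erode the inversion at C2. The ambident phenol may also be alkylated at carbon.
- **Fallback:** it makes the C2–O1 bond by base-mediated epoxide opening and corrects C3 afterwards. It sets out from 5 and 6 and comes back at 8.
- Aqueous NaOH in t-BuOH–THF isomerises 5 by Payne rearrangement, with inversion at C3. The equilibrium should lie on the side of the disubstituted aryl-conjugated epoxide, {(2S,3S)-3-[3,4-bis(benzyloxy)phenyl]oxiran-2-yl}methanol F6.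
- The caesium aryloxide of 6 (Cs2CO3, DMF, gentle heating) opens F6 at the benzylic carbon with inversion at C2 to (2S,3R)-3-[3,5-bis(benzyloxy)phenoxy]-3-[3,4-bis(benzyloxy)phenyl]propane-1,2-diol F7.
- Selective benzoylation of the primary hydroxyl (BzCl, pyridine, low temperature) gives (2S,3R)-3-[3,5-bis(benzyloxy)phenoxy]-3-[3,4-bis(benzyloxy)phenyl]-2-hydroxypropyl benzoate F8.
- MsCl–Et3N gives (2S,3R)-3-[3,5-bis(benzyloxy)phenoxy]-3-[3,4-bis(benzyloxy)phenyl]-2-(methylsulfonyloxy)propyl benzoate F9.
- K2CO3 in MeOH cleaves the benzoate, and the primary alkoxide displaces the mesylate with a second inversion at C3. This should deliver 8 with the same configuration as the Mitsunobu route.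

Third, step 2.
- **Risk:** epoxidation of the monosubstituted alkene may be sluggish, the rate difference between the enantiomers may be too small, and titanium may open or ionise the electron-rich benzylic epoxy alcohol.
- **Fallback:** it separates the two tasks, an enzyme setting C2 and the substrate directing C3. It sets out from 4 and comes back at 5.
- Candida antarctica lipase B with vinyl acetate in MTBE should acylate the (R)-carbinol, in line with the empirical size rule for lipase acylation of secondary alcohols. The product is (R)-1-[3,4-bis(benzyloxy)phenyl]prop-2-en-1-yl acetate F10, which is separated from the unreacted alcohol.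
- K2CO3 in MeOH gives (R)-1-[3,4-bis(benzyloxy)phenyl]prop-2-en-1-ol F11.
- Hydroxyl-directed epoxidation with VO(acac)2 (cat.) and t-BuOOH in CH2Cl2 at 0 °C should favour the erythro isomer for a carbinol bearing an unsubstituted vinyl group. This gives 5 after chromatographic removal of the minor diastereomer.

**Further compounds**
F1 | step 4 | 3,5-bis(benzyloxy)-2-iodophenol | Oc1cc(OCc2ccccc2)cc(OCc2ccccc2)c1I
F2 | step 4 | (2R)-2-{(R)-[3,5-bis(benzyloxy)-2-iodophenoxy][3,4-bis(benzyloxy)phenyl]methyl}oxirane | Ic1c(OCc2ccccc2)cc(OCc2ccccc2)cc1O[C@@H]([C@H]1CO1)c1ccc(OCc2ccccc2)c(OCc2ccccc2)c1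
F3 | step 4 | (1R,2S)-1-[3,5-bis(benzyloxy)-2-iodophenoxy]-1-[3,4-bis(benzyloxy)phenyl]-3-bromopropan-2-ol | Ic1c(OCc2ccccc2)cc(OCc2ccccc2)cc1O[C@@H]([C@H](O)CBr)c1ccc(OCc2ccccc2)c(OCc2ccccc2)c1
F4 | step 4 | triethylsilyl ether of F3 | Ic1c(OCc2ccccc2)cc(OCc2ccccc2)cc1O[C@@H]([C@H](O[Si](CC)(CC)CC)CBr)c1ccc(OCc2ccccc2)c(OCc2ccccc2)c1
F5 | step 4 | 5,7,3',4'-tetra-O-benzyl-3-O-triethylsilyl-(−)-epicatechin | CC[Si](CC)(CC)O[C@@H]1Cc2c(OCc3ccccc3)cc(OCc3ccccc3)cc2O[C@@H]1c1ccc(OCc2ccccc2)c(OCc2ccccc2)c1
F6 | step 3 | {(2S,3S)-3-[3,4-bis(benzyloxy)phenyl]oxiran-2-yl}methanol | OC[C@@H]1O[C@H]1c1ccc(OCc2ccccc2)c(OCc2ccccc2)c1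
F7 | step 3 | (2S,3R)-3-[3,5-bis(benzyloxy)phenoxy]-3-[3,4-bis(benzyloxy)phenyl]propane-1,2-diol | c1c(OCc2ccccc2)cc(OCc2ccccc2)cc1O[C@@H]([C@@H](O)CO)c1ccc(OCc2ccccc2)c(OCc2ccccc2)c1
F8 | step 3 | (2S,3R)-3-[3,5-bis(benzyloxy)phenoxy]-3-[3,4-bis(benzyloxy)phenyl]-2-hydroxypropyl benzoate | c1c(OCc2ccccc2)cc(OCc2ccccc2)cc1O[C@@H]([C@@H](O)COC(=O)c1ccccc1)c1ccc(OCc2ccccc2)c(OCc2ccccc2)c1
F9 | step 3 | (2S,3R)-3-[3,5-bis(benzyloxy)phenoxy]-3-[3,4-bis(benzyloxy)phenyl]-2-(methylsulfonyloxy)propyl benzoate | c1c(OCc2ccccc2)cc(OCc2ccccc2)cc1O[C@@H]([C@@H](OS(C)(=O)=O)COC(=O)c1ccccc1)c1ccc(OCc2ccccc2)c(OCc2ccccc2)c1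
F10 | step 2 | (R)-1-[3,4-bis(benzyloxy)phenyl]prop-2-en-1-yl acetate | C=C[C@@H](OC(C)=O)c1ccc(OCc2ccccc2)c(OCc2ccccc2)c1
F11 | step 2 | (R)-1-[3,4-bis(benzyloxy)phenyl]prop-2-en-1-ol | C=C[C@@H](O)c1ccc(OCc2ccccc2)c(OCc2ccccc2)c1
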